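The route rests on disconnecting O1–C2 of the dihydrofuran ring (O1, C2, C3, C3a, C7a). C2 is benzylic and para to the C4′ oxygen of the pendant aryl ring B, so it can arise as the methide carbon of a para-quinone methide that the C7a oxygen of benzo ring A captures. One oxidation of an open-chain bisphenol thus forms O1–C2, closes the five-membered ring and sets C2 trans to the existing C3 centre. The precursor is an (R)-2,3-diarylpropan-1-ol with a free 4-hydroxy-3-methoxybenzyl unit, a free ortho phenol on 5-brominated ring A and the C3 hydroxymethyl group; C3 comes from an auxiliary-controlled enolate benzylation, and the bromide later becomes the hydroxypropenyl chain.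

Key step: step 12

Remark: the chelated Z-enolate model of the alkylation requires the (R)-enantiomer of 4-benzyl-2-oxazolidinone to give the (R) centre at C3 (the (S)-auxiliary would lead to the antipode), so the (R)-auxiliary is used.

Step 1
Reactants: 1 5-bromo-2-hydroxy-3-methoxybenzaldehyde
Product: 2 5-bromo-3-methoxy-2-(triisopropylsilyloxy)benzaldehyde
Conditions: TIPSOTf, 2,6-lutidine, CH2Cl2, 0 °C → rt
Reagents that add atoms: triisopropylsilyl trifluoromethanesulfonate, CC(C)[Si](C(C)C)(C(C)C)OS(=O)(=O)C(F)(F)F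
Why: Silylation of the phenol with a silyl triflate and a hindered pyridine base should succeed even at this flanked, hydrogen-bonded hydroxyl, and the resulting triisopropylsilyl ether tolerates ylides, aqueous acid, amide bases and borohydride yet is later cleaved by fluoride without touching the aryl bromide.

Step 2
Reactants: 2 5-bromo-3-methoxy-2-(triisopropylsilyloxy)benzaldehyde
Product: 3 [4-bromo-2-methoxy-6-(2-methoxyethenyl)phenoxy]triisopropylsilane (E/Z mixture)
Conditions: Ph3P(CH2OMe)Cl, KHMDS, THF, 0 °C; then 2, 0 °C → rt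
Reagents that add atoms: (methoxymethyl)triphenylphosphonium chloride, COC[P+](c1ccccc1)(c1ccccc1)c1ccccc1.[Cl-]
Why: Wittig olefination of the non-enolisable aldehyde with the methoxymethylene ylide is a standard one-carbon homologation, and the E/Z mixture of enol ethers is of no consequence because both isomers hydrolyse to the same aldehyde.

Step 3
Reactants: 3 [4-bromo-2-methoxy-6-(2-methoxyethenyl)phenoxy]triisopropylsilane
Product: 4 2-[5-bromo-3-methoxy-2-(triisopropylsilyloxy)phenyl]acetaldehyde
Conditions: 2 M aq. HCl, THF, 50 °C; crude product used directly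
Reagents that add atoms: water, O
Why: Acid-catalysed enol ether hydrolysis (protonation at the β-carbon, hydration of the oxocarbenium ion, loss of methanol) should release the arylacetaldehyde while the acid-stable aryl silyl ether stays in place.

Step 4
Reactants: 4 2-[5-bromo-3-methoxy-2-(triisopropylsilyloxy)phenyl]acetaldehyde
Product: 5 2-[5-bromo-3-methoxy-2-(triisopropylsilyloxy)phenyl]acetic acid
Conditions: NaClO2, NaH2PO4, 2-methyl-2-butene, t-BuOH/H2O, 0 °C → rt
Reagents that add atoms: sodium chlorite, [Na+].[O-]Cl=O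
Why: Pinnick oxidation should turn the aldehyde into the carboxylic acid under buffered conditions, the alkene scavenger removing hypochlorous acid before it can chlorinate the electron-rich ring.

Step 5
Reactants: 5 2-[5-bromo-3-methoxy-2-(triisopropylsilyloxy)phenyl]acetic acid; 6 (R)-4-benzyl-1,3-oxazolidin-2-one
Product: 8 (R)-4-benzyl-3-{[5-bromo-3-methoxy-2-(triisopropylsilyloxy)phenyl]acetyl}-1,3-oxazolidin-2-one, via mixed pivalic anhydride 7 (not isolated)
Conditions: PivCl, Et3N, THF, −20 °C; then LiCl, 6, −20 °C → rt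
Reagents that add atoms: none
Why: N-Acylation of the oxazolidinone through the mixed pivalic anhydride should take place at the less hindered arylacetyl carbonyl, with lithium chloride and triethylamine activating the auxiliary so that no strong base is needed.

Step 6
Reactants: 9 vanillin (4-hydroxy-3-methoxybenzaldehyde)
Product: 10 3-methoxy-4-(triisopropylsilyloxy)benzaldehyde
Conditions: TIPSCl, imidazole, DMF, rt
Reagents that add atoms: chlorotriisopropylsilane, CC(C)[Si](Cl)(C(C)C)C(C)C
Why: Imidazole-promoted silylation of the phenol should protect ring B as a fluoride-labile ether that withstands hydride reduction, bromination and the enolate alkylation.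

Step 7
Reactants: 10 3-methoxy-4-(triisopropylsilyloxy)benzaldehyde
Product: 11 [3-methoxy-4-(triisopropylsilyloxy)phenyl]methanol
Conditions: NaBH4, MeOH, 0 °C
Reagents that add atoms: none
Why: Sodium borohydride reduction of the aromatic aldehyde should give the benzylic alcohol without affecting the aryl silyl ether.

Step 8
Reactants: 11 [3-methoxy-4-(triisopropylsilyloxy)phenyl]methanol
Product: 12 [4-(bromomethyl)-2-methoxyphenoxy]triisopropylsilane
Conditions: PBr3 (0.4 equiv), Et2O, 0 °C; used at once
Reagents that add atoms: phosphorus tribromide, BrP(Br)Br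
Why: Substitution of the activated benzylic alcohol by bromide with phosphorus tribromide (through the phosphite ester) is fast at 0 °C, and the electron-rich bromide is used at once because it ionises readily.

Step 9
Reactants: 8 (R)-4-benzyl-3-{[5-bromo-3-methoxy-2-(triisopropylsilyloxy)phenyl]acetyl}-1,3-oxazolidin-2-one; 12 [4-(bromomethyl)-2-methoxyphenoxy]triisopropylsilane
Product: 14 (R)-4-benzyl-3-{(R)-2-[5-bromo-3-methoxy-2-(triisopropylsilyloxy)phenyl]-3-[3-methoxy-4-(triisopropylsilyloxy)phenyl]propanoyl}-1,3-oxazolidin-2-one, via sodium Z-enolate 13 (not isolated)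
Conditions: NaHMDS, THF, −78 °C; then 12, −78 → −40 °C; AcOH quench
Reagents that add atoms: none
Why: Evans asymmetric alkylation: the chelated sodium Z-enolate 13 should be attacked by the reactive benzylic bromide on the face opposite the benzyl group at C4 of the (R)-auxiliary, which sets the new α-centre (the future C3) as R.

Step 10
Reactants: 14 (R)-4-benzyl-3-{(R)-2-[5-bromo-3-methoxy-2-(triisopropylsilyloxy)phenyl]-3-[3-methoxy-4-(triisopropylsilyloxy)phenyl]propanoyl}-1,3-oxazolidin-2-one
Product: 15 (R)-2-[5-bromo-3-methoxy-2-(triisopropylsilyloxy)phenyl]-3-[3-methoxy-4-(triisopropylsilyloxy)phenyl]propan-1-ol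
Conditions: LiBH4, MeOH (1 equiv), THF, 0 °C
Reagents that add atoms: none
Why: Reductive cleavage of the N-acyl oxazolidinone with lithium borohydride should attack the exocyclic carbonyl, releasing the primary alcohol and the recoverable auxiliary under weakly basic conditions that leave the α-aryl centre, the silyl ethers and the aryl bromide intact.

Step 11
Reactants: 15 (R)-2-[5-bromo-3-methoxy-2-(triisopropylsilyloxy)phenyl]-3-[3-methoxy-4-(triisopropylsilyloxy)phenyl]propan-1-ol
Product: 16 (R)-2-(5-bromo-2-hydroxy-3-methoxyphenyl)-3-(4-hydroxy-3-methoxyphenyl)propan-1-ol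
Conditions: TBAF (2.4 equiv), AcOH (2.4 equiv), THF, 0 °C → rt
Reagents that add atoms: none
Why: Fluoride-mediated desilylation should cleave both aryl silyl ethers, and buffering with acetic acid keeps the phenols protonated so that the electron-rich bisphenol is not exposed to basic, oxidation-prone conditions.

Step 12
Reactants: 16 (R)-2-(5-bromo-2-hydroxy-3-methoxyphenyl)-3-(4-hydroxy-3-methoxyphenyl)propan-1-ol
Product: 18 4-[(2S,3R)-5-bromo-3-(hydroxymethyl)-7-methoxy-2,3-dihydro-1-benzofuran-2-yl]-2-methoxyphenol, via para-quinone methide 17 (not isolated)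
Conditions: Ag2O (1.5 equiv), CH2Cl2/acetone (0.01 M), rt, dark, argon; filtration through Celite
Reagents that add atoms: none
Why: Silver(I) oxide should oxidise the phenols to phenoxyl radicals on its surface, and only the ring-B radical can go on, by loss of a benzylic hydrogen from its para CH2 group, to the para-quinone methide 17, whose exocyclic carbon (the future C2) is then attacked by the ring-A phenol in a 1,6-conjugate addition that rearomatises ring B. This is oxidative para-quinone methide generation from a 4-alkyl-2-methoxyphenol followed by intramolecular phenol capture, the established way to phenylcoumarans. The dihydrofuran ring closes in a 5-exo-trig mode, O1 adding to the exocyclic methide carbon. C2 is controlled by the C3 centre: in the closing transition state the quinoid ring avoids the hydroxymethyl group, so the aryl group should end up trans to CH2OH, which is also the more stable arrangement, giving (2S,3R). The step needs oxidation of ring B in preference to ring A and cyclisation in preference to intermolecular coupling; ring A carries bromine at its para position and has no free ortho position, so its radical can neither form a para-quinone methide nor couple through carbon, while high dilution and a limited amount of oxidant should hold back 5–5′ dimerisation of ring B and over-oxidation of the product.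

Step 13
Reactants: 18 4-[(2S,3R)-5-bromo-3-(hydroxymethyl)-7-methoxy-2,3-dihydro-1-benzofuran-2-yl]-2-methoxyphenol
Product: 19 [(2S,3R)-5-bromo-2-(3,4-dimethoxyphenyl)-7-methoxy-2,3-dihydro-1-benzofuran-3-yl]methanol
Conditions: MeI, K2CO3, acetone, rt
Reagents that add atoms: iodomethane, CI
Why: Williamson etherification: carbonate deprotonates only the phenol, so methyl iodide should methylate O4′ and leave the primary alcohol free, which also removes the last oxidisable phenol before the palladium step.

Step 14
Reactants: 19 [(2S,3R)-5-bromo-2-(3,4-dimethoxyphenyl)-7-methoxy-2,3-dihydro-1-benzofuran-3-yl]methanol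
Product: 20 methyl (E)-3-[(2S,3R)-2-(3,4-dimethoxyphenyl)-3-(hydroxymethyl)-7-methoxy-2,3-dihydro-1-benzofuran-5-yl]prop-2-enoate
Conditions: methyl acrylate, Pd(OAc)2 (5 mol%), P(o-tol)3 (10 mol%), Et3N, DMF, 100 °C
Reagents that add atoms: methyl acrylate, C=CC(=O)OC
Why: Mizoroki–Heck reaction: oxidative addition of palladium(0) into the unhindered aryl bromide, syn-insertion of the acrylate and syn-β-hydride elimination should give the E enoate, with the free alcohol and both stereocentres not involved.

Step 15
Reactants: 20 methyl (E)-3-[(2S,3R)-2-(3,4-dimethoxyphenyl)-3-(hydroxymethyl)-7-methoxy-2,3-dihydro-1-benzofuran-5-yl]prop-2-enoate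
Product: 21 Hierochin B [(E)-3-[(2S,3R)-2-(3,4-dimethoxyphenyl)-3-(hydroxymethyl)-7-methoxy-2,3-dihydro-1-benzofuran-5-yl]prop-2-en-1-ol]
Conditions: DIBAL-H (4 equiv), CH2Cl2, −78 °C; aq. Rochelle salt
Reagents that add atoms: none
Why: DIBAL-H should reduce the conjugated ester by 1,2-addition to the allylic alcohol with retention of the E geometry, the excess reagent allowing for the hydroxyl group that is deprotonated first.

Compound list

1 | 5-bromo-2-hydroxy-3-methoxybenzaldehyde | COc1cc(Br)cc(C=O)c1O | starting material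
2 | 5-bromo-3-methoxy-2-(triisopropylsilyloxy)benzaldehyde | COc1cc(Br)cc(C=O)c1O[Si](C(C)C)(C(C)C)C(C)C | intermediate
3 | [4-bromo-2-methoxy-6-(2-methoxyethenyl)phenoxy]triisopropylsilane (E/Z mixture) | COC=Cc1cc(Br)cc(OC)c1O[Si](C(C)C)(C(C)C)C(C)C | intermediate
4 | 2-[5-bromo-3-methoxy-2-(triisopropylsilyloxy)phenyl]acetaldehyde | O=CCc1cc(Br)cc(OC)c1O[Si](C(C)C)(C(C)C)C(C)C | intermediate
5 | 2-[5-bromo-3-methoxy-2-(triisopropylsilyloxy)phenyl]acetic acid | OC(=O)Cc1cc(Br)cc(OC)c1O[Si](C(C)C)(C(C)C)C(C)C | intermediate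
6 | (R)-4-benzyl-1,3-oxazolidin-2-one | O=C1N[C@H](Cc2ccccc2)CO1 | starting material
7 | mixed pivalic anhydride of acid 5 (formed in the flask) | CC(C)(C)C(=O)OC(=O)Cc1cc(Br)cc(OC)c1O[Si](C(C)C)(C(C)C)C(C)C | intermediate
8 | (R)-4-benzyl-3-{[5-bromo-3-methoxy-2-(triisopropylsilyloxy)phenyl]acetyl}-1,3-oxazolidin-2-one | O=C(Cc1cc(Br)cc(OC)c1O[Si](C(C)C)(C(C)C)C(C)C)N1[C@H](Cc2ccccc2)COC1=O | intermediate
9 | vanillin (4-hydroxy-3-methoxybenzaldehyde) | COc1cc(C=O)ccc1O | starting material
10 | 3-methoxy-4-(triisopropylsilyloxy)benzaldehyde | COc1cc(C=O)ccc1O[Si](C(C)C)(C(C)C)C(C)C | intermediate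
11 | [3-methoxy-4-(triisopropylsilyloxy)phenyl]methanol | COc1cc(CO)ccc1O[Si](C(C)C)(C(C)C)C(C)C | intermediate
12 | [4-(bromomethyl)-2-methoxyphenoxy]triisopropylsilane | COc1cc(CBr)ccc1O[Si](C(C)C)(C(C)C)C(C)C | intermediate
13 | sodium Z-enolate of imide 8 (formed in the flask) | [Na+].[O-]/C(=C\c1cc(Br)cc(OC)c1O[Si](C(C)C)(C(C)C)C(C)C)N1[C@H](Cc2ccccc2)COC1=O | intermediate
14 | (R)-4-benzyl-3-{(R)-2-[5-bromo-3-methoxy-2-(triisopropylsilyloxy)phenyl]-3-[3-methoxy-4-(triisopropylsilyloxy)phenyl]propanoyl}-1,3-oxazolidin-2-one | COc1cc(C[C@@H](C(=O)N2[C@H](Cc3ccccc3)COC2=O)c2cc(Br)cc(OC)c2O[Si](C(C)C)(C(C)C)C(C)C)ccc1O[Si](C(C)C)(C(C)C)C(C)C | intermediate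
15 | (R)-2-[5-bromo-3-methoxy-2-(triisopropylsilyloxy)phenyl]-3-[3-methoxy-4-(triisopropylsilyloxy)phenyl]propan-1-ol | COc1cc(C[C@@H](CO)c2cc(Br)cc(OC)c2O[Si](C(C)C)(C(C)C)C(C)C)ccc1O[Si](C(C)C)(C(C)C)C(C)C | intermediate
16 | (R)-2-(5-bromo-2-hydroxy-3-methoxyphenyl)-3-(4-hydroxy-3-methoxyphenyl)propan-1-ol | COc1cc(C[C@@H](CO)c2cc(Br)cc(OC)c2O)ccc1O | intermediate
17 | para-quinone methide of 16, 4-[(R)-2-(5-bromo-2-hydroxy-3-methoxyphenyl)-3-hydroxypropylidene]-2-methoxycyclohexa-2,5-dien-1-one (formed in the flask, alkene geometry undefined) | COC1=CC(=C[C@@H](CO)c2cc(Br)cc(OC)c2O)C=CC1=O | intermediate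
18 | 4-[(2S,3R)-5-bromo-3-(hydroxymethyl)-7-methoxy-2,3-dihydro-1-benzofuran-2-yl]-2-methoxyphenol | COc1cc([C@H]2Oc3c(OC)cc(Br)cc3[C@@H]2CO)ccc1O | intermediate
19 | [(2S,3R)-5-bromo-2-(3,4-dimethoxyphenyl)-7-methoxy-2,3-dihydro-1-benzofuran-3-yl]methanol | COc1ccc([C@H]2Oc3c(OC)cc(Br)cc3[C@@H]2CO)cc1OC | intermediate
20 | methyl (E)-3-[(2S,3R)-2-(3,4-dimethoxyphenyl)-3-(hydroxymethyl)-7-methoxy-2,3-dihydro-1-benzofuran-5-yl]prop-2-enoate | COc1ccc([C@H]2Oc3c(OC)cc(/C=C/C(=O)OC)cc3[C@@H]2CO)cc1OC | intermediate
21 | Hierochin B, (E)-3-[(2S,3R)-2-(3,4-dimethoxyphenyl)-3-(hydroxymethyl)-7-methoxy-2,3-dihydro-1-benzofuran-5-yl]prop-2-en-1-ol | COc1ccc([C@H]2Oc3c(OC)cc(/C=C/CO)cc3[C@@H]2CO)cc1OC | target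

Total step count: 15. Longest linear sequence: 12 steps (steps 1–5 and 9–15).

Steps most likely to fail

1. Step 12 (oxidative ring closure). What may go wrong: oxidation spread over both phenols, carbon–carbon coupling of phenoxyl radicals, tautomerisation of the methide to a stilbene before capture, or over-oxidation of the cyclised phenol. Fallback: O1–C2 is formed by ionisation of a benzylic alcohol instead of by C–H oxidation. It sets out from acid 5, which is coupled as in step 5, but to (S)-4-benzyl-2-oxazolidinone, to give the antipodal-auxiliary imide F1. A boron-mediated syn aldol reaction (Bu2BOTf, i-Pr2NEt, CH2Cl2, −78 → 0 °C) with 3,4-dimethoxybenzaldehyde should give the β-hydroxy imide F2; its non-chelated Zimmerman–Traxler transition state attacks the enolate face opposite to that of a chelated alkylation, so the (S)-auxiliary delivers the same C3 configuration as the main route. LiBH4 reduction should give the diol F3 and TBAF the phenol diol F4. Acid (BF3·OEt2 or TsOH, CH2Cl2, 0 °C) then ionises the electron-rich benzylic alcohol, the ring-A phenol closes the trans ring, and the route is rejoined at 19.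

2. Step 9 (enolate benzylation). What may go wrong: ionisation or self-condensation of the electron-rich benzylic bromide before C-alkylation, sluggish reaction of the hindered aryl-substituted enolate, and loss of configuration at the acidic α-aryl centre by proton exchange. Fallback: C3 is set by catalytic asymmetric hydrogenation instead of enolate alkylation. It sets out from acid 5 and aldehyde 10: Perkin condensation (Ac2O, Et3N, 110 °C) should give the (E)-2,3-diarylacrylic acid F5. Hydrogenation with a chiral iridium or rhodium phosphine catalyst (H2, MeOH, Et3N), the ligand antipode chosen for the R acid, should give the saturated acid F6. Reduction with BH3·SMe2 (THF, 0 °C) rejoins the route at 15.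

3. Step 3 (enol ether hydrolysis). What may go wrong: aldol self-condensation or air oxidation of the liberated arylacetaldehyde, or partial loss of the silyl ether in acid. Fallback: the acid is reached through an alcohol instead of through an enol ether and a free aldehyde. It sets out from aldehyde 2: methylenation (Ph3P=CH2, THF, 0 °C) should give the styrene F7, anti-Markovnikov hydroboration–oxidation (9-BBN, THF; then NaBO3·4H2O) the 2-arylethanol F8, and oxidation with TEMPO/PhI(OAc)2 in MeCN/H2O rejoins the route at acid 5.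

Further compounds

F1 | step 12 | (S)-4-benzyl-3-{[5-bromo-3-methoxy-2-(triisopropylsilyloxy)phenyl]acetyl}-1,3-oxazolidin-2-one | O=C(Cc1cc(Br)cc(OC)c1O[Si](C(C)C)(C(C)C)C(C)C)N1[C@@H](Cc2ccccc2)COC1=O
F2 | step 12 | (S)-4-benzyl-3-{(2S,3S)-2-[5-bromo-3-methoxy-2-(triisopropylsilyloxy)phenyl]-3-(3,4-dimethoxyphenyl)-3-hydroxypropanoyl}-1,3-oxazolidin-2-one | COc1ccc([C@@H](O)[C@@H](C(=O)N2[C@@H](Cc3ccccc3)COC2=O)c2cc(Br)cc(OC)c2O[Si](C(C)C)(C(C)C)C(C)C)cc1OC
F3 | step 12 | (1S,2R)-2-[5-bromo-3-methoxy-2-(triisopropylsilyloxy)phenyl]-1-(3,4-dimethoxyphenyl)propane-1,3-diol | COc1ccc([C@@H](O)[C@@H](CO)c2cc(Br)cc(OC)c2O[Si](C(C)C)(C(C)C)C(C)C)cc1OC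
F4 | step 12 | (1S,2R)-2-(5-bromo-2-hydroxy-3-methoxyphenyl)-1-(3,4-dimethoxyphenyl)propane-1,3-diol | COc1ccc([C@@H](O)[C@@H](CO)c2cc(Br)cc(OC)c2O)cc1OC
F5 | step 9 | (E)-2-[5-bromo-3-methoxy-2-(triisopropylsilyloxy)phenyl]-3-[3-methoxy-4-(triisopropylsilyloxy)phenyl]prop-2-enoic acid | COc1cc(/C=C(/C(=O)O)c2cc(Br)cc(OC)c2O[Si](C(C)C)(C(C)C)C(C)C)ccc1O[Si](C(C)C)(C(C)C)C(C)C
F6 | step 9 | (R)-2-[5-bromo-3-methoxy-2-(triisopropylsilyloxy)phenyl]-3-[3-methoxy-4-(triisopropylsilyloxy)phenyl]propanoic acid | COc1cc(C[C@@H](C(=O)O)c2cc(Br)cc(OC)c2O[Si](C(C)C)(C(C)C)C(C)C)ccc1O[Si](C(C)C)(C(C)C)C(C)C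
F7 | step 3 | (4-bromo-2-ethenyl-6-methoxyphenoxy)triisopropylsilane | C=Cc1cc(Br)cc(OC)c1O[Si](C(C)C)(C(C)C)C(C)C
F8 | step 3 | 2-[5-bromo-3-methoxy-2-(triisopropylsilyloxy)phenyl]ethan-1-ol | OCCc1cc(Br)cc(OC)c1O[Si](C(C)C)(C(C)C)C(C)C
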